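- The south-west flask lost more L than it made D: by 0.417 d, 26 percentage points of L had gone against 3.3% of D formed, so the first instants sent L somewhere these two columns do not show.

| setting | south-west | south-east | flask |
|---|---|---|---|
| L | 1 M | 1 M | 1.0 M |
| Z | 2 mol% | 4 mol% | 2 mol% |
| X | 11 mM | 11 mM | 11 mM |
| temperature | 35 °C | 30 °C | 35 °C |
| remark | the very flask that is asked about, followed so far | run made earlier |  |
| time |  |  | 8.0 d |

| run | time / d | D / % | L / % |
|---|---|---|---|
| south-west | 0.417 | 3.3 | 73.8 |
| south-west | 1.25 | 7.2 | 47.8 |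
| south-west | 2.50 | 9.7 | 29.7 |
| south-west | 3.00 | 10.5 | 26.2 |
| south-west | 5.00 | 12.0 | 17.1 |
| south-west | 6.00 | 12.2 | 14.2 |
| south-west | 8.00 | 12.6 | 10.6 |
| south-east | 2.08 | 17.4 | 37.4 |
| south-east | 4.00 | 20.5 | 22.6 |
| south-east | 6.00 | 21.5 | 17.1 |
| south-east | 8.00 | 21.0 | 14.5 |
| south-east | 10.0 | 20.8 | 13.5 |
| south-east | 12.0 | 19.9 | 13.0 |
| south-east | 15.0 | 19.6 | 11.7 |

(readings scatter by 0.3 percentage points)

- ochre: change nothing and wait 8.0 d more
- green: at 8.0 d take out 90% of the D then present, then wait 8.0 d
- blue: at 8.0 d raise the temperature by 20 K, then wait 8.0 d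
- amber: at 8.0 d add Z, 100% of the amount charged, then wait 8.0 d

- D, in percent of the L first charged, at 8.0 d
- which option adds most D ("none" when 2 percentage points or less is all one gets) (ochre / green / blue / amber / none)
- D present, with what was taken out counted in, in percent of the L first charged, after green
- D present, with what was taken out counted in, in percent of the L first charged, after amber

- D that was removed still counts
- additions bring no volume worth counting

- In the middle of the south-west run, from 2.50 d to 5.00 d, L fell from 29.7% to 17.1% while D crept from 9.7% to 12.0%. What I watched next was the two columns taken together.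
- The end shows best in the south-east run, with 4 mol% of Z. There [D]/[L] climbed from 0.465 at 2.08 d to 1.68 at 15.0 d, while D itself drifted down from 21.5%.
- I took that last reading as the ceiling ratio, the [D]/[L] towards which Z carries a flask, an apparent equilibrium constant, and I assumed that temperature leaves it unmoved.
- The south-west flask stood at 1.19 at 8.00 d, which is 0.150 of a power of ten below the ceiling. I committed to the reading 12.6% for now.
- For ochre, amber and blue I counted the 23.2% of L plus D in the south-west flask as kept whole, which was an assumption of my reckoning. At the ceiling that pool holds 14.5% of D, a gain of 1.9 points, which is less than 2 points.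
- Green takes out 11.3% and leaves 1.26% of D, so the ratio drops to 0.119, 1.15 powers of ten below the ceiling.
- I reckoned the 11.9% of L plus D left in that flask to reach the ceiling within the wait, with 7.43% standing as D. Counting what was taken out, I reckoned 18.8%, and green was my choice.
- The forecast gave 12.6%, none as best, 13.2% after green and 13.7% after amber, holding that “D therefore levels off mainly because L is nearly gone”, so it parted from me on green.
- The flask gave 12.4%, with green best at 18.3%, against my 18.8%. Amber gave 11.2% against my 14.5%, and ochre moved D by −0.81 points.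

    L + Z ⇌ D + Z, rate k1*[L]*[Z] forward; the back reaction follows from the equilibrium constant (K = 1.40, k = 0.00890 M⁻¹ min⁻¹, Ea = 58.0 kJ mol⁻¹, ΔH = −2.00 kJ mol⁻¹)
    D + Z ⇌ Q + Z, rate k2*[Z]*[D] forward; the back reaction follows from the equilibrium constant (K = 0.620, k = 0.0520 M⁻¹ min⁻¹, Ea = 71.0 kJ mol⁻¹, ΔH = −41.0 kJ mol⁻¹)
    Q + Z ⇌ L + Z, rate k3*[Z]*[Q] forward; the back reaction follows from the equilibrium constant (k = 0.00130 M⁻¹ min⁻¹, Ea = 63.0 kJ mol⁻¹)
    2 L → E (k = 2.40 × 10⁻⁴ M⁻¹ min⁻¹, Ea = 97.0 kJ mol⁻¹)
    Z + X → G (k = 8.20 M⁻¹ min⁻¹, Ea = 42.0 kJ mol⁻¹)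
    D + Z ⇌ J + Z, rate k6*[Z]*[D] forward; the back reaction follows from the equilibrium constant (K = 0.340, k = 0.00300 M⁻¹ min⁻¹, Ea = 62.0 kJ mol⁻¹, ΔH = −11.0 kJ mol⁻¹)
    (constants at 35 °C)

- At 8.00 d in the asked flask the exchange of L and D alone had a relaxation half-life of 3.51 d, shorter than the 8.0 d wait, and the exchange of D and Q alone had 0.394 d, shorter again. A second flask, like the asked one but with 3.4 mol% of Z, stood at a [D]/[L] of 1.55 at 8.0 d; its L plus D, shared by the ceiling ratio, gives 18.5% of D, and that flask held 18.0%.

(All runs come from a simulation with made-up constants; scatter was added.)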